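**Retrosynthetic overview** (rings: butenolide A, cyclohexene B, cyclobutane C, spiro phthalide D)
1. Ring A is opened last: the (Z)-butylidene butenolide comes from silver-catalysed 5-exo-dig lactonisation of the 2-en-4-ynoic acid set free from tert-butyl ester 25; the alkyne goes back to enol triflate 17 and pent-1-yne.
2. Ring D is cut at the spiro C–aryl and C–O bonds: cyclobutanone 21 plus the aryl Grignard reagent from methyl 2-iodobenzoate, added from the convex face.
3. The feature the strategy rests on: the tetrasubstituted C=C of ring B carries the carboxyl carbon on one end and an oxygenated carbon on the other, and sits between the two cis ring-fusion CH groups of ring C. This is the enol of a cyclic β-keto ester (16), cut by a Dieckmann condensation between a CH2CO2C(CH3)3 arm and a CH2CH2CO2CH3 arm of all-cis cyclobutane 15.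
4. Cyclobutane 15 is traced to the [2+2] adduct of propylketene and cyclopentadiene (endo propyl), exo-face reduction, lipase resolution, cleavage of the cyclopentene, and arm differentiation through a cyclic anhydride.
5. Order of ring formation: C (step 1), B (step 10), D (step 15), A (step 16).

Key step: step 10

Assumption: the lipase of step 3 is taken to acylate the (6S)-alcohol faster, so the (6R)-alcohol needed is recovered unreacted; if the preference is the reverse, the same alcohol is obtained from the acetate fraction with K2CO3 in MeOH.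

**Step 1**
Reactants: 1 pentanoyl chloride; 2 cyclopenta-1,3-diene
Product: 4 rac-(1S*,5S*,7R*)-7-propylbicyclo[3.2.0]hept-2-en-6-one (propyl endo), via propylketene 3 (not isolated)
Conditions: Et3N (slow addition), excess 2, hexane, 0 °C to rt
Reagents that add atoms: none
Why: Dehydrochlorination gives propylketene, which adds to cyclopentadiene in a thermal ketene–alkene [2+2] cycloaddition (carbonyl carbon to the diene terminus); the ring enforces the cis fusion and the propyl group should take the endo position under kinetic control, as is usual for monoalkylketenes.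

**Step 2**
Reactants: 4 rac-(1S*,5S*,7R*)-7-propylbicyclo[3.2.0]hept-2-en-6-one
Product: 5 rac-(1S*,5S*,6R*,7R*)-7-propylbicyclo[3.2.0]hept-2-en-6-ol
Conditions: LiBH(sec-C4H9)3, THF, −78 °C; then NaOH, H2O2
Reagents that add atoms: none
Why: Hydride reduction of a cyclobutanone with a bulky borohydride should occur from the open convex (exo) face, placing the hydroxyl endo, cis to the propyl group and the cyclopentene ring, while the cold aprotic conditions spare the epimerisable α-propyl centre.

**Step 3**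
Reactants: 5 rac-(1S*,5S*,6R*,7R*)-7-propylbicyclo[3.2.0]hept-2-en-6-ol
Product: 6 (1S,5S,6R,7R)-7-propylbicyclo[3.2.0]hept-2-en-6-ol
Conditions: Burkholderia cepacia lipase (immobilised), vinyl acetate, MTBE, 30 °C, run to just over half conversion, then chromatography
Reagents that add atoms: none
Why: Lipase-catalysed transesterification serves as a kinetic resolution of the secondary alcohol: one enantiomer is acetylated and separated, the other is recovered, and no stereocenter is formed.

**Step 4**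
Reactants: 6 (1S,5S,6R,7R)-7-propylbicyclo[3.2.0]hept-2-en-6-ol
Product: 7 tert-butyldimethyl{[(1S,5S,6R,7R)-7-propylbicyclo[3.2.0]hept-2-en-6-yl]oxy}silane
Conditions: TBSOTf, 2,6-lutidine, CH2Cl2, 0 °C
Reagents that add atoms: tert-butyldimethylsilyl trifluoromethanesulfonate, CC(C)(C)[Si](C)(C)OS(=O)(=O)C(F)(F)F
Why: Silyl ether formation with the silyl triflate should overcome the hindrance of the concave-face alcohol; no stereocenter is touched.

**Step 5**
Reactants: 7 tert-butyldimethyl{[(1S,5S,6R,7R)-7-propylbicyclo[3.2.0]hept-2-en-6-yl]oxy}silane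
Product: 9 (1S,2S,3R,4R)-3-[(tert-butyldimethylsilyl)oxy]-2-(carboxymethyl)-4-propylcyclobutane-1-carboxylic acid, via dialdehyde 8 (not isolated)
Conditions: O3, CH2Cl2/MeOH, −78 °C; Me2S; then NaClO2, NaH2PO4, 2-methylbut-2-ene, t-BuOH/H2O, rt
Reagents that add atoms: ozone, [O-][O+]=O; sodium chlorite, [Na+].[O-]Cl=O
Why: Ozonolysis of the cyclopentene with reductive work-up followed by Pinnick oxidation of both aldehydes gives the two carboxyl arms without base, so the formyl-bearing ring centre should keep its cis configuration.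

**Step 6**
Reactants: 9 (1S,2S,3R,4R)-3-[(tert-butyldimethylsilyl)oxy]-2-(carboxymethyl)-4-propylcyclobutane-1-carboxylic acid
Product: 11 (1S,2S,3R,4R)-2-(2-tert-butoxy-2-oxoethyl)-3-[(tert-butyldimethylsilyl)oxy]-4-propylcyclobutane-1-carboxylic acid, via cyclic anhydride 10 (not isolated)
Conditions: Ac2O, 60 °C, then evaporation; KOC(CH3)3 (1.05 equiv), THF, −40 to 0 °C; aq HCl to pH 3
Reagents that add atoms: potassium tert-butoxide, CC(C)(C)[O-].[K+]
Why: Dehydration closes the cis-fused six-membered anhydride, and alcoholysis by the bulky tert-butoxide should take place at the carbonyl next to the CH2 group, not at the one bound to the congested ring carbon (regioselective opening of an unsymmetrical cyclic anhydride), which differentiates the two arms.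

**Step 7**
Reactants: 11 (1S,2S,3R,4R)-2-(2-tert-butoxy-2-oxoethyl)-3-[(tert-butyldimethylsilyl)oxy]-4-propylcyclobutane-1-carboxylic acid
Product: 12 tert-butyl 2-[(1S,2R,3R,4S)-2-[(tert-butyldimethylsilyl)oxy]-4-(hydroxymethyl)-3-propylcyclobutyl]acetate
Conditions: BH3·SMe2, THF, 0 °C to rt; MeOH
Reagents that add atoms: none
Why: Borane reduces a carboxylic acid much faster than an ester (chemoselective acid reduction), so only the ring-bound carboxyl should be taken to the primary alcohol.

**Step 8**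
Reactants: 12 tert-butyl 2-[(1S,2R,3R,4S)-2-[(tert-butyldimethylsilyl)oxy]-4-(hydroxymethyl)-3-propylcyclobutyl]acetate
Product: 14 methyl (2E)-3-[(1S,2S,3R,4R)-2-(2-tert-butoxy-2-oxoethyl)-3-[(tert-butyldimethylsilyl)oxy]-4-propylcyclobutyl]prop-2-enoate, via aldehyde 13 (not isolated)
Conditions: Dess–Martin periodinane, NaHCO3, CH2Cl2, 0 °C to rt; then Ph3P=CHCO2CH3, rt
Reagents that add atoms: methyl (triphenylphosphoranylidene)acetate, COC(=O)C=P(c1ccccc1)(c1ccccc1)c1ccccc1
Why: Dess–Martin oxidation and in-situ Wittig olefination with a stabilised ylide under neutral conditions should give the (E)-enoate without isolating the epimerisable all-cis aldehyde.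

**Step 9**
Reactants: 14 methyl (2E)-3-[(1S,2S,3R,4R)-2-(2-tert-butoxy-2-oxoethyl)-3-[(tert-butyldimethylsilyl)oxy]-4-propylcyclobutyl]prop-2-enoate
Product: 15 methyl 3-[(1S,2S,3R,4R)-2-(2-tert-butoxy-2-oxoethyl)-3-[(tert-butyldimethylsilyl)oxy]-4-propylcyclobutyl]propanoate
Conditions: H2 (1 atm), Pd/C, EtOAc, rt
Reagents that add atoms: none
Why: Catalytic hydrogenation of the conjugated alkene; the silyl ether and both esters are inert and no stereocenter is formed.

**Step 10**
Reactants: 15 methyl 3-[(1S,2S,3R,4R)-2-(2-tert-butoxy-2-oxoethyl)-3-[(tert-butyldimethylsilyl)oxy]-4-propylcyclobutyl]propanoate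
Product: 16 tert-butyl (1R,6S,7R,8R)-8-[(tert-butyldimethylsilyl)oxy]-3-hydroxy-7-propylbicyclo[4.2.0]oct-2-ene-2-carboxylate (enol form)
Conditions: KOC(CH3)3 (2.2 equiv), THF, 0 °C to rt; AcOH
Reagents that add atoms: none
Why: KOC(CH3)3 deprotonates reversibly α to both esters, but only the enolate of the tert-butyl ester finds a reactive partner: it adds to the methyl ester carbonyl, methoxide is lost, and the β-keto ester is at once deprotonated to its stabilised enolate, which drives the reaction (Dieckmann condensation of a mixed tert-butyl/methyl diester, the closest known reaction type). Ring B closes in a 6-exo-trig mode between the α-carbon of the acetate arm and the propanoate carbonyl carbon, which become C2 and C3 of the bicyclo[4.2.0]octene. No stereocenter is created: C2 ends as an sp2 carbon of the enol, and the cis ring fusion is inherited from the cis arms of 15. The selectivity needed is regiochemical, because attack of the propanoate enolate on the acetate ester would give the isomeric 3-oxo-4-carboxylate; the poorly electrophilic tert-butyl ester should suppress that mode. The four cyclobutane CH centres are not α to a carbonyl group and cannot epimerise under the base, and the silyl ether keeps the C8 oxygen out of the reaction.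

**Step 11**
Reactants: 16 tert-butyl (1R,6S,7R,8R)-8-[(tert-butyldimethylsilyl)oxy]-3-hydroxy-7-propylbicyclo[4.2.0]oct-2-ene-2-carboxylate
Product: 17 tert-butyl (1R,6S,7R,8R)-8-[(tert-butyldimethylsilyl)oxy]-7-propyl-3-[(trifluoromethanesulfonyl)oxy]bicyclo[4.2.0]oct-2-ene-2-carboxylate
Conditions: NaH, THF, 0 °C; PhN(SO2CF3)2, 0 °C to rt
Reagents that add atoms: N-phenylbis(trifluoromethanesulfonimide), O=S(=O)(N(c1ccccc1)S(=O)(=O)C(F)(F)F)C(F)(F)F
Why: O-Sulfonylation of the sodium enolate of the β-keto ester (enol triflate formation) fixes the tetrasubstituted C2=C3 alkene.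

**Step 12**
Reactants: 17 tert-butyl (1R,6S,7R,8R)-8-[(tert-butyldimethylsilyl)oxy]-7-propyl-3-[(trifluoromethanesulfonyl)oxy]bicyclo[4.2.0]oct-2-ene-2-carboxylate; 18 pent-1-yne
Product: 19 tert-butyl (1R,6S,7R,8R)-8-[(tert-butyldimethylsilyl)oxy]-3-(pent-1-yn-1-yl)-7-propylbicyclo[4.2.0]oct-2-ene-2-carboxylate
Conditions: PdCl2(PPh3)2 (cat.), CuI (cat.), Et3N, DMF, rt
Reagents that add atoms: none
Why: Sonogashira coupling of an electron-poor enol triflate with a terminal alkyne installs the five-carbon chain at C3; it is placed before the ketone is unveiled so that no triflate is exposed to fluoride or to the Grignard reagent.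

**Step 13**
Reactants: 19 tert-butyl (1R,6S,7R,8R)-8-[(tert-butyldimethylsilyl)oxy]-3-(pent-1-yn-1-yl)-7-propylbicyclo[4.2.0]oct-2-ene-2-carboxylate
Product: 20 tert-butyl (1R,6S,7R,8R)-8-hydroxy-3-(pent-1-yn-1-yl)-7-propylbicyclo[4.2.0]oct-2-ene-2-carboxylate
Conditions: HF·pyridine, pyridine, THF, 0 °C to rt
Reagents that add atoms: none
Why: Fluoride-mediated cleavage of the silyl ether under buffered conditions should leave the tert-butyl ester and the enyne untouched.

**Step 14**
Reactants: 20 tert-butyl (1R,6S,7R,8R)-8-hydroxy-3-(pent-1-yn-1-yl)-7-propylbicyclo[4.2.0]oct-2-ene-2-carboxylate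
Product: 21 tert-butyl (1R,6S,7R)-8-oxo-3-(pent-1-yn-1-yl)-7-propylbicyclo[4.2.0]oct-2-ene-2-carboxylate
Conditions: Dess–Martin periodinane, NaHCO3, CH2Cl2, 0 °C
Reagents that add atoms: none
Why: Dess–Martin oxidation of the secondary cyclobutanol under buffered neutral conditions is chosen so that the α-propyl centre of the cyclobutanone is not epimerised.

**Step 15**
Reactants: 21 tert-butyl (1R,6S,7R)-8-oxo-3-(pent-1-yn-1-yl)-7-propylbicyclo[4.2.0]oct-2-ene-2-carboxylate; 22 methyl 2-iodobenzoate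
Product: 25 tert-butyl (1R,6S,7R,8R)-3'-oxo-3-(pent-1-yn-1-yl)-7-propyl-3'H-spiro[bicyclo[4.2.0]oct-2-ene-8,1'-[2]benzofuran]-2-carboxylate, via arylmagnesium chloride 23 (not isolated), via magnesium alkoxide 24 (not isolated)
Conditions: 22, i-PrMgCl·LiCl, THF, −40 °C; then 21, LaCl3·2LiCl, −40 to 0 °C; aq NH4Cl
Reagents that add atoms: none
Why: Iodine–magnesium exchange gives the ester-bearing aryl Grignard reagent, whose 1,2-addition to the strained ketone should occur from the convex face opposite to the six-membered ring and the propyl group (aryl anti, oxygen syn to them), after which the tertiary alkoxide acylates itself on the ortho ester to close the spiro phthalide (Grignard addition–lactonisation).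

**Step 16**
Reactants: 25 tert-butyl (1R,6S,7R,8R)-3'-oxo-3-(pent-1-yn-1-yl)-7-propyl-3'H-spiro[bicyclo[4.2.0]oct-2-ene-8,1'-[2]benzofuran]-2-carboxylate
Product: 27 CNP0248594.2 (target), via enynoic acid 26 (not isolated)
Conditions: CF3CO2H, CH2Cl2, 0 °C; evaporation; AgNO3 (cat.), acetone, rt, dark
Reagents that add atoms: none
Why: Acidolysis of the tert-butyl ester frees the ring-constrained (Z)-2-en-4-ynoic acid, and silver-catalysed anti-oxymetalation of the alkyne in the 5-exo-dig mode followed by protodemetalation should give the (Z)-butylidene butenolide.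

**Compound list**
1 | pentanoyl chloride | CCCCC(Cl)=O | starting material
2 | cyclopenta-1,3-diene (freshly distilled from its commercial dimer) | C1C=CC=C1 | starting material
3 | propylketene (pent-1-en-1-one) | CCCC=C=O | intermediate (not isolated)
4 | rac-(1S*,5S*,7R*)-7-propylbicyclo[3.2.0]hept-2-en-6-one, propyl endo (racemate; the enantiomer carried on is drawn) | C1=C[C@H]2[C@@H](CCC)C(=O)[C@H]2C1 | intermediate
5 | rac-(1S*,5S*,6R*,7R*)-7-propylbicyclo[3.2.0]hept-2-en-6-ol, OH and propyl endo (racemate; the enantiomer carried on is drawn) | C1=C[C@H]2[C@@H](CCC)[C@@H](O)[C@H]2C1 | intermediate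
6 | (1S,5S,6R,7R)-7-propylbicyclo[3.2.0]hept-2-en-6-ol | C1=C[C@H]2[C@@H](CCC)[C@@H](O)[C@H]2C1 | intermediate
7 | tert-butyldimethyl{[(1S,5S,6R,7R)-7-propylbicyclo[3.2.0]hept-2-en-6-yl]oxy}silane | C1=C[C@H]2[C@@H](CCC)[C@@H](O[Si](C)(C)C(C)(C)C)[C@H]2C1 | intermediate
8 | (1S,2S,3R,4R)-3-[(tert-butyldimethylsilyl)oxy]-2-(2-oxoethyl)-4-propylcyclobutane-1-carbaldehyde (all-cis) | O=C[C@H]1[C@@H](CCC)[C@@H](O[Si](C)(C)C(C)(C)C)[C@H]1CC=O | intermediate (not isolated)
9 | (1S,2S,3R,4R)-3-[(tert-butyldimethylsilyl)oxy]-2-(carboxymethyl)-4-propylcyclobutane-1-carboxylic acid | OC(=O)[C@H]1[C@@H](CCC)[C@@H](O[Si](C)(C)C(C)(C)C)[C@H]1CC(O)=O | intermediate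
10 | (1S,6S,7R,8R)-7-[(tert-butyldimethylsilyl)oxy]-8-propyl-3-oxabicyclo[4.2.0]octane-2,4-dione | O=C1OC(=O)[C@H]2[C@@H](CCC)[C@@H](O[Si](C)(C)C(C)(C)C)[C@H]2C1 | intermediate (not isolated)
11 | (1S,2S,3R,4R)-2-(2-tert-butoxy-2-oxoethyl)-3-[(tert-butyldimethylsilyl)oxy]-4-propylcyclobutane-1-carboxylic acid | OC(=O)[C@H]1[C@@H](CCC)[C@@H](O[Si](C)(C)C(C)(C)C)[C@H]1CC(=O)OC(C)(C)C | intermediate
12 | tert-butyl 2-[(1S,2R,3R,4S)-2-[(tert-butyldimethylsilyl)oxy]-4-(hydroxymethyl)-3-propylcyclobutyl]acetate | OC[C@H]1[C@@H](CCC)[C@@H](O[Si](C)(C)C(C)(C)C)[C@H]1CC(=O)OC(C)(C)C | intermediate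
13 | tert-butyl 2-[(1S,2R,3R,4S)-2-[(tert-butyldimethylsilyl)oxy]-4-formyl-3-propylcyclobutyl]acetate | O=C[C@H]1[C@@H](CCC)[C@@H](O[Si](C)(C)C(C)(C)C)[C@H]1CC(=O)OC(C)(C)C | intermediate (not isolated)
14 | methyl (2E)-3-[(1S,2S,3R,4R)-2-(2-tert-butoxy-2-oxoethyl)-3-[(tert-butyldimethylsilyl)oxy]-4-propylcyclobutyl]prop-2-enoate | COC(=O)/C=C/[C@H]1[C@@H](CCC)[C@@H](O[Si](C)(C)C(C)(C)C)[C@H]1CC(=O)OC(C)(C)C | intermediate
15 | methyl 3-[(1S,2S,3R,4R)-2-(2-tert-butoxy-2-oxoethyl)-3-[(tert-butyldimethylsilyl)oxy]-4-propylcyclobutyl]propanoate (key-step precursor) | COC(=O)CC[C@H]1[C@@H](CCC)[C@@H](O[Si](C)(C)C(C)(C)C)[C@H]1CC(=O)OC(C)(C)C | intermediate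
16 | tert-butyl (1R,6S,7R,8R)-8-[(tert-butyldimethylsilyl)oxy]-3-hydroxy-7-propylbicyclo[4.2.0]oct-2-ene-2-carboxylate, enol form (key-step product) | CC(C)(C)OC(=O)C2=C(O)CC[C@H]1[C@@H](CCC)[C@@H](O[Si](C)(C)C(C)(C)C)[C@@H]21 | intermediate
17 | tert-butyl (1R,6S,7R,8R)-8-[(tert-butyldimethylsilyl)oxy]-7-propyl-3-[(trifluoromethanesulfonyl)oxy]bicyclo[4.2.0]oct-2-ene-2-carboxylate | CC(C)(C)OC(=O)C2=C(OS(=O)(=O)C(F)(F)F)CC[C@H]1[C@@H](CCC)[C@@H](O[Si](C)(C)C(C)(C)C)[C@@H]21 | intermediate
18 | pent-1-yne | CCCC#C | starting material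
19 | tert-butyl (1R,6S,7R,8R)-8-[(tert-butyldimethylsilyl)oxy]-3-(pent-1-yn-1-yl)-7-propylbicyclo[4.2.0]oct-2-ene-2-carboxylate | CC(C)(C)OC(=O)C2=C(C#CCCC)CC[C@H]1[C@@H](CCC)[C@@H](O[Si](C)(C)C(C)(C)C)[C@@H]21 | intermediate
20 | tert-butyl (1R,6S,7R,8R)-8-hydroxy-3-(pent-1-yn-1-yl)-7-propylbicyclo[4.2.0]oct-2-ene-2-carboxylate | CC(C)(C)OC(=O)C2=C(C#CCCC)CC[C@H]1[C@@H](CCC)[C@@H](O)[C@@H]21 | intermediate
21 | tert-butyl (1R,6S,7R)-8-oxo-3-(pent-1-yn-1-yl)-7-propylbicyclo[4.2.0]oct-2-ene-2-carboxylate (cis-fused; propyl cis to the six-membered ring) | CC(C)(C)OC(=O)C2=C(C#CCCC)CC[C@H]1[C@@H](CCC)C(=O)[C@@H]21 | intermediate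
22 | methyl 2-iodobenzoate | COC(=O)c1ccccc1I | starting material
23 | [2-(methoxycarbonyl)phenyl]magnesium chloride | COC(=O)c1ccccc1[Mg]Cl | intermediate (not isolated)
24 | chloromagnesium alkoxide of tert-butyl (1R,6S,7R,8R)-8-hydroxy-8-[2-(methoxycarbonyl)phenyl]-3-(pent-1-yn-1-yl)-7-propylbicyclo[4.2.0]oct-2-ene-2-carboxylate | CC(C)(C)OC(=O)C2=C(C#CCCC)CC[C@H]1[C@@H](CCC)[C@](O[Mg]Cl)(c3ccccc3C(=O)OC)[C@@H]21 | intermediate (not isolated)
25 | tert-butyl (1R,6S,7R,8R)-3'-oxo-3-(pent-1-yn-1-yl)-7-propyl-3'H-spiro[bicyclo[4.2.0]oct-2-ene-8,1'-[2]benzofuran]-2-carboxylate (lactone oxygen cis to propyl and to the six-membered ring) | CC(C)(C)OC(=O)C2=C(C#CCCC)CC[C@H]1[C@@H](CCC)[C@@]3(OC(=O)c4ccccc43)[C@@H]21 | intermediate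
26 | (1R,6S,7R,8R)-3'-oxo-3-(pent-1-yn-1-yl)-7-propyl-3'H-spiro[bicyclo[4.2.0]oct-2-ene-8,1'-[2]benzofuran]-2-carboxylic acid | OC(=O)C2=C(C#CCCC)CC[C@H]1[C@@H](CCC)[C@@]3(OC(=O)c4ccccc43)[C@@H]21 | intermediate (not isolated)
27 | CNP0248594.2: (Z)-butylidene butenolide fused to the cyclohexene of the spiro phthalide core, cyclobutane centres as in 25 | CCC/C=C1\OC(=O)C2=C1CC[C@H]1[C@@H](CCC)[C@@]3(OC(=O)c4ccccc43)[C@@H]21 | target

**Step count and risks**
Total steps: 16. Longest linear sequence: 16 steps (from 1 and 2 to 27).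

The three steps most likely to fail:

1. Step 3. The enzyme may discriminate the enantiomers poorly, or not acylate at all, because the carbinol sits on the concave face between two cis ring substituents. The fallback sets out from 5 and comes back at 6. Racemic 5 is acylated with (1S)-(−)-camphanic chloride (Et3N, DMAP, CH2Cl2) to give two diastereomeric esters. The ester of the wanted alcohol, (1S,5S,6R,7R)-7-propylbicyclo[3.2.0]hept-2-en-6-yl (1S)-camphanate F1, is separated by chromatography or crystallisation and cleaved with KOH in MeOH/H2O to give 6.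

2. Step 6. The alkoxide may attack the ring-bound carbonyl as well, or deprotonate the anhydride instead of adding to it. The fallback sets out from 9 and comes back at 12; it differentiates the arms by ester hydrolysis rates. Diacid 9 is converted with (CH3)3SiCHN2 (MeOH/toluene) into methyl (1S,2S,3R,4R)-3-[(tert-butyldimethylsilyl)oxy]-2-(2-methoxy-2-oxoethyl)-4-propylcyclobutane-1-carboxylate F2. One equivalent of LiOH (THF/H2O, 0 °C) should hydrolyse only the unhindered CH2CO2CH3 ester, giving 2-[(1S,2R,3R,4S)-2-[(tert-butyldimethylsilyl)oxy]-4-(methoxycarbonyl)-3-propylcyclobutyl]acetic acid F3. Di-tert-butyl dicarbonate, DMAP and t-BuOH turn the acid into methyl (1S,2S,3R,4R)-2-(2-tert-butoxy-2-oxoethyl)-3-[(tert-butyldimethylsilyl)oxy]-4-propylcyclobutane-1-carboxylate F4. LiBH4 (THF, rt) then reduces the methyl ester but not the tert-butyl ester and gives 12.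

3. Step 15. The basic aryl nucleophile may enolise the strained ketone and so epimerise the propyl-bearing centre, or the tertiary cyclobutanolate may fragment before it lactonises. The fallback sets out from 21 and comes back at 25; it separates C–C bond formation from lactone closure. 1-Bromo-2-iodobenzene and i-PrMgCl·LiCl (THF, −40 °C) give 2-bromophenylmagnesium chloride F5. With LaCl3·2LiCl at −78 °C this adds to 21, and a cold quench gives tert-butyl (1R,6S,7R,8R)-8-(2-bromophenyl)-8-hydroxy-3-(pent-1-yn-1-yl)-7-propylbicyclo[4.2.0]oct-2-ene-2-carboxylate F6. Palladium-catalysed carbonylative lactonisation (Pd(OAc)2, 1,3-bis(diphenylphosphino)propane, CO 1 atm, Et3N, DMF, 80 °C) then closes the phthalide and gives 25.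

**Further compounds**
F1 | step 3 | (1S,5S,6R,7R)-7-propylbicyclo[3.2.0]hept-2-en-6-yl (1S)-camphanate | C1=C[C@H]2[C@@H](CCC)[C@@H](OC(=O)[C@@]34CC[C@@](C)(C(=O)O3)C4(C)C)[C@H]2C1
F2 | step 6 | methyl (1S,2S,3R,4R)-3-[(tert-butyldimethylsilyl)oxy]-2-(2-methoxy-2-oxoethyl)-4-propylcyclobutane-1-carboxylate | COC(=O)[C@H]1[C@@H](CCC)[C@@H](O[Si](C)(C)C(C)(C)C)[C@H]1CC(=O)OC
F3 | step 6 | 2-[(1S,2R,3R,4S)-2-[(tert-butyldimethylsilyl)oxy]-4-(methoxycarbonyl)-3-propylcyclobutyl]acetic acid | COC(=O)[C@H]1[C@@H](CCC)[C@@H](O[Si](C)(C)C(C)(C)C)[C@H]1CC(O)=O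
F4 | step 6 | methyl (1S,2S,3R,4R)-2-(2-tert-butoxy-2-oxoethyl)-3-[(tert-butyldimethylsilyl)oxy]-4-propylcyclobutane-1-carboxylate | COC(=O)[C@H]1[C@@H](CCC)[C@@H](O[Si](C)(C)C(C)(C)C)[C@H]1CC(=O)OC(C)(C)C
F5 | step 15 | 2-bromophenylmagnesium chloride | Brc1ccccc1[Mg]Cl
F6 | step 15 | tert-butyl (1R,6S,7R,8R)-8-(2-bromophenyl)-8-hydroxy-3-(pent-1-yn-1-yl)-7-propylbicyclo[4.2.0]oct-2-ene-2-carboxylate | CC(C)(C)OC(=O)C2=C(C#CCCC)CC[C@H]1[C@@H](CCC)[C@](O)(c3ccccc3Br)[C@@H]21
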